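**Strategy.** The enol-ether oxygen bridge is formed last. A 14-membered carbocyclic cycloalkyne (C9≡C10; C1 = isopropylidene-bearing carbon, C2 = ketone) that already holds the epoxy ketone, the tertiary acetate and a free C6 hydroxyl is built by Nozaki–Hiyama fragment union (C1–C2) and ring-closing alkyne metathesis. Gold(I)-catalysed transannular 5-exo-dig anti-hydroalkoxylation then joins O6 to C9: this one bond closes the oxolane and the 13-membered oxacycle (O, C9–C14, C1–C6) together and sets the (Z)-enol ether. The step exploits the pent-4-yn-1-ol relationship between the C6 hydroxyl and the ring alkyne.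

Key step: step 19

Assumption: locants Cn use cembrane numbering of the target (C1 = ring carbon bearing the isopropylidene group, C2 = ketone carbon, C3/C4 = epoxide carbons, C6 and C9 = carbons joined by the ether oxygen, C8 = methyl-bearing oxolane carbon, C12 = acetoxy carbon); where the enantiomer of a chiral ligand or promoter is not named, it is the one that gives the descriptor shown.

**Route**

Step 1
Reactants: 1 methyl 3-methylbut-2-enoate
Product: 2 tert-butyl[(1-methoxy-3-methylbuta-1,3-dien-1-yl)oxy]dimethylsilane (ketene acetal geometry not controlled; it is lost in step 3)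
Conditions: LDA, THF, −78 °C; TBSCl, DMPU, −78 °C → rt
Reagents that add atoms: tert-butyldimethylsilyl chloride, CC(C)(C)[Si](C)(C)Cl
Why: γ-Deprotonation of the senecioate gives the lithium dienolate, which is O-silylated to the vinylketene silyl acetal (silyl dienol ether formation).

Step 2
Reactants: 3 (E)-but-2-enal; 4 ethynyltri(propan-2-yl)silane
Product: 5 (3S)-3-methyl-5-[tri(propan-2-yl)silyl]pent-4-ynal
Conditions: [Rh(OAc)(C2H4)2]2 (2.5 mol %), DTBM-SEGPHOS (6 mol %), MeOH, 40 °C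
Reagents that add atoms: none
Why: Rhodium-catalysed asymmetric conjugate alkynylation of an enal, in which the bulky silyl group suppresses alkyne dimerisation and the chiral bisphosphine–rhodium alkynyl selects one enantioface, setting C8 (S).

Step 3
Reactants: 5 (3S)-3-methyl-5-[tri(propan-2-yl)silyl]pent-4-ynal; 2 tert-butyl[(1-methoxy-3-methylbuta-1,3-dien-1-yl)oxy]dimethylsilane
Product: 6 methyl (2E,5R,7S)-5-hydroxy-3,7-dimethyl-9-[tri(propan-2-yl)silyl]non-2-en-8-ynoate
Conditions: preformed B-phenyl oxazaborolidinone of N-tosyltryptophan (0.5 equiv), iPrOH (1.1 equiv), EtCN, −78 °C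
Reagents that add atoms: none
Why: Vinylogous Mukaiyama aldol reaction in which the γ-carbon of the dienolate adds to the Si face of the boron-bound aldehyde, giving the (E)-enoate directly and setting C6 (R) under promoter control, with the minor diastereomer removable by chromatography.

Step 4
Reactants: 6 methyl (2E,5R,7S)-5-hydroxy-3,7-dimethyl-9-[tri(propan-2-yl)silyl]non-2-en-8-ynoate
Product: 7 methyl (2E,5R,7S)-5-hydroxy-3,7-dimethylnon-2-en-8-ynoate
Conditions: TBAF (1.1 equiv), THF, 0 °C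
Reagents that add atoms: none
Why: Fluoride-induced protodesilylation of the alkynylsilane, which should leave the hydroxy enoate untouched at 0 °C.

Step 5
Reactants: 7 methyl (2E,5R,7S)-5-hydroxy-3,7-dimethylnon-2-en-8-ynoate
Product: 8 methyl (2E,5R,7S)-3,7-dimethyl-5-[(triethylsilyl)oxy]non-2-en-8-ynoate
Conditions: TESCl, imidazole, CH2Cl2, 0 °C
Reagents that add atoms: chlorotriethylsilane, CC[Si](Cl)(CC)CC
Why: Silylation of the secondary alcohol masks O6, which would otherwise open the later C3–C4 epoxide and quench the organometallic steps.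

Step 6
Reactants: 8 methyl (2E,5R,7S)-3,7-dimethyl-5-[(triethylsilyl)oxy]non-2-en-8-ynoate
Product: 9 (2E,5R,7S)-3,7-dimethyl-5-[(triethylsilyl)oxy]non-2-en-8-yn-1-ol
Conditions: DIBAL-H (2.3 equiv), CH2Cl2, −78 °C; Rochelle salt work-up
Reagents that add atoms: none
Why: 1,2-Reduction of the enoate to the (E)-allylic alcohol by hydride transfer, with alkyne and silyl ether inert at −78 °C.

Step 7
Reactants: 9 (2E,5R,7S)-3,7-dimethyl-5-[(triethylsilyl)oxy]non-2-en-8-yn-1-ol
Product: 10 (2E,5R,7S)-3,7-dimethyl-5-[(triethylsilyl)oxy]dec-2-en-8-yn-1-ol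
Conditions: n-BuLi (2.1 equiv), THF, −78 → −20 °C; MeI (1.1 equiv), −78 °C → rt
Reagents that add atoms: iodomethane, CI
Why: Acetylide alkylation of the alkoxide/acetylide dianion occurs at carbon only (lithium alkoxides are inert to MeI in THF) and installs the methyl cap needed for alkyne metathesis.

Step 8
Reactants: 10 (2E,5R,7S)-3,7-dimethyl-5-[(triethylsilyl)oxy]dec-2-en-8-yn-1-ol
Product: 11 {(2S,3S)-3-methyl-3-[(2R,4S)-4-methyl-2-[(triethylsilyl)oxy]hept-5-yn-1-yl]oxiran-2-yl}methanol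
Conditions: Ti(OiPr)4 (10 mol %), L-(+)-diethyl tartrate (12 mol %), t-BuOOH, 4 Å MS, CH2Cl2, −20 °C
Reagents that add atoms: tert-butyl hydroperoxide, CC(C)(C)OO
Why: Sharpless asymmetric epoxidation of an (E)-trisubstituted allylic alcohol, where L-(+)-tartrate delivers oxygen to the face that gives the (2S,3S)-epoxy alcohol (as with geraniol), setting C3 and C4 under reagent control.

Step 9
Reactants: 11 {(2S,3S)-3-methyl-3-[(2R,4S)-4-methyl-2-[(triethylsilyl)oxy]hept-5-yn-1-yl]oxiran-2-yl}methanol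
Product: 12 (2R,3S)-3-methyl-3-[(2R,4S)-4-methyl-2-[(triethylsilyl)oxy]hept-5-yn-1-yl]oxirane-2-carbaldehyde
Conditions: Dess–Martin periodinane, NaHCO3, CH2Cl2, 0 °C → rt
Reagents that add atoms: none
Why: Buffered Dess–Martin oxidation should give the epoxy aldehyde without epoxide opening or epimerisation of the non-enolisable oxirane C–H.

Step 10
Reactants: 13 6-methylhept-5-en-2-one
Product: 14 (2R)-2-methyl-2-(4-methylpent-3-en-1-yl)oxirane
Conditions: Me3S(O)I, NaH, THF; La–Li3–tris(binaphthoxide) (5 mol %), tris(2,4,6-trimethoxyphenyl)phosphine oxide (5 mol %), 5 Å MS, rt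
Reagents that add atoms: trimethylsulfoxonium iodide, C[S+](C)(C)=O.[I-]
Why: Catalytic asymmetric Corey–Chaykovsky epoxidation of a methyl ketone, in which the La/Li binaphthoxide binds ketone and ylide and differentiates methyl from the alkyl chain, setting the oxygenated quaternary C12 (R).

Step 11
Reactants: 14 (2R)-2-methyl-2-(4-methylpent-3-en-1-yl)oxirane; 15 prop-1-yn-1-yllithium
Product: 16 (5R)-5,9-dimethyldec-8-en-2-yn-5-ol
Conditions: BF3·OEt2, THF, −78 °C
Reagents that add atoms: none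
Why: Yamaguchi–Hirao alkynylation, in which the alkynyl borate opens the epoxide by SN2 attack at the unsubstituted carbon, so the quaternary C–O stereocentre is not touched.

Step 12
Reactants: 16 (5R)-5,9-dimethyldec-8-en-2-yn-5-ol
Product: 17 (5R)-5,9-dimethyldec-8-en-2-yn-5-yl acetate
Conditions: Ac2O, Et3N, DMAP, CH2Cl2, 40 °C
Reagents that add atoms: acetic anhydride, CC(=O)OC(C)=O
Why: DMAP-catalysed acylation of the tertiary alcohol at oxygen, with no change at the stereocentre.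

Step 13
Reactants: 17 (5R)-5,9-dimethyldec-8-en-2-yn-5-yl acetate
Product: 18 (5R,8E)-10-hydroxy-5,9-dimethyldec-8-en-2-yn-5-yl acetate
Conditions: SeO2 (0.3 equiv), t-BuOOH, salicylic acid (cat.), CH2Cl2, rt
Reagents that add atoms: tert-butyl hydroperoxide, CC(C)(C)OO (oxygen relayed by catalytic selenium dioxide, O=[Se]=O)
Why: Sharpless–Umbreit allylic oxidation (ene reaction then [2,3]-shift) oxidises the (E)-methyl group of the only alkene present, giving the (E)-allylic alcohol.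

Step 14
Reactants: 18 (5R,8E)-10-hydroxy-5,9-dimethyldec-8-en-2-yn-5-yl acetate
Product: 19 (5R,8E)-10-bromo-5,9-dimethyldec-8-en-2-yn-5-yl acetate
Conditions: CBr4, PPh3, CH2Cl2, 0 °C
Reagents that add atoms: carbon tetrabromide, BrC(Br)(Br)Br
Why: Appel bromination by SN2 displacement at the primary allylic carbon, which keeps the E geometry.

Step 15
Reactants: 19 (5R,8E)-10-bromo-5,9-dimethyldec-8-en-2-yn-5-yl acetate; 12 (2R,3S)-3-methyl-3-[(2R,4S)-4-methyl-2-[(triethylsilyl)oxy]hept-5-yn-1-yl]oxirane-2-carbaldehyde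
Product: 20 (5R)-8-{hydroxy[(2S,3S)-3-methyl-3-{(2R,4S)-4-methyl-2-[(triethylsilyl)oxy]hept-5-yn-1-yl}oxiran-2-yl]methyl}-5,9-dimethyldec-9-en-2-yn-5-yl acetate (mixture at C8 of the decenyne chain and at the carbinol carbon)
Conditions: CrCl2 (4 equiv), 4 Å MS, THF, rt
Reagents that add atoms: none
Why: Nozaki–Hiyama allylation, in which the allylchromium(III) species adds through its γ-carbon (C1) to the aldehyde via a chair transition state, forming C1–C2 and the isopropenyl group; the two new centres form as a mixture and are both erased in step 16.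

Step 16
Reactants: 20 (5R)-8-{hydroxy[(2S,3S)-3-methyl-3-{(2R,4S)-4-methyl-2-[(triethylsilyl)oxy]hept-5-yn-1-yl}oxiran-2-yl]methyl}-5,9-dimethyldec-9-en-2-yn-5-yl acetate
Product: 22 (5R)-5,9-dimethyl-8-{[(2R,3S)-3-methyl-3-{(2R,4S)-4-methyl-2-[(triethylsilyl)oxy]hept-5-yn-1-yl}oxiran-2-yl]carbonyl}dec-8-en-2-yn-5-yl acetate, via deconjugated isopropenyl ketone 21 (not isolated)
Conditions: Dess–Martin periodinane, NaHCO3, CH2Cl2, 0 °C → rt; thiosulfate/bicarbonate wash; crude in CH2Cl2, DBU (0.5 equiv), rt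
Reagents that add atoms: none
Why: Alcohol oxidation followed by base-mediated prototropic isomerisation, in which DBU removes the doubly activated C1–H and γ-reprotonation of the dienolate moves the double bond into conjugation as the tetrasubstituted isopropylidene enone, erasing C1.

Step 17
Reactants: 22 (5R)-5,9-dimethyl-8-{[(2R,3S)-3-methyl-3-{(2R,4S)-4-methyl-2-[(triethylsilyl)oxy]hept-5-yn-1-yl}oxiran-2-yl]carbonyl}dec-8-en-2-yn-5-yl acetate
Product: 23 (3R,4S,6R,8S,12R)-12-acetoxy-3,4-epoxy-6-[(triethylsilyl)oxy]cembra-1(15)-en-9-yn-2-one (14-membered carbocycle)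
Conditions: [Mo(≡C–C6H4-4-OMe)(OSiPh3)3] (10 mol %), 5 Å MS, toluene (2 mM), rt → 60 °C
Reagents that add atoms: none
Why: Ring-closing alkyne metathesis, in which the molybdenum alkylidyne exchanges the two methyl-capped alkyne termini through metallacyclobutadienes and expels but-2-yne (trapped by the sieves) to close the strain-free 14-membered cycloalkyne without touching any stereocentre, the alkene, the epoxy ketone, the ester or the silyl ether.

Step 18
Reactants: 23 (3R,4S,6R,8S,12R)-12-acetoxy-3,4-epoxy-6-[(triethylsilyl)oxy]cembra-1(15)-en-9-yn-2-one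
Product: 24 (3R,4S,6R,8S,12R)-12-acetoxy-3,4-epoxy-6-hydroxycembra-1(15)-en-9-yn-2-one
Conditions: HF·pyridine, pyridine, THF, 0 °C
Reagents that add atoms: none
Why: Buffered fluoride desilylation removes the triethylsilyl ether, while the trans-epoxide between O6 and the ketone prevents hemiketal formation and the acetate and epoxy ketone tolerate these conditions.

Step 19
Reactants: 24 (3R,4S,6R,8S,12R)-12-acetoxy-3,4-epoxy-6-hydroxycembra-1(15)-en-9-yn-2-one
Product: 25 (3R,4S,6R,8S,9Z,12R)-12-acetoxy-3,4:6,9-diepoxycembra-1(15),9-dien-2-one (target)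
Conditions: JohnPhosAu(MeCN)SbF6 (5 mol %), 2,6-di-tert-butylpyridine (10 mol %), 4 Å MS, CH2Cl2, 0 °C → rt; Et3N quench, chromatography on Et3N-deactivated silica
Reagents that add atoms: none
Why: Cationic gold(I) π-activates the C9≡C10 bond and the C6 hydroxyl, held in a pent-4-yn-1-ol array, attacks C9 anti to gold; protodeauration of the vinylgold species with retention places O and H trans, which is the (9Z) geometry of 25. The closest known reaction type is the gold-catalysed cycloisomerisation of 4-alkyn-1-ols to (Z)-2-alkylidene oxolanes and its transannular use on cycloalkynes made by alkyne metathesis. The oxolane (O–C6–C7–C8–C9) closes in the 5-exo-dig mode, and the same O–C9 bond closes the 13-membered oxacycle (O, C9–C14, C1–C6) as a transannular contraction of the 14-membered carbocycle, so both rings appear in one event and no ring is closed afterwards. No stereocentre is created: C6 and C8 come from steps 3 and 2 and fix the trans relationship of the C8 methyl and the C6 side chain on the oxolane, while the C9=C10 geometry is fixed by the anti-addition mechanism. The step needs attack at C9 (5-exo) over C10 (6-endo), secured by the shorter tether, the C8 methyl branch and the inductively withdrawing C12 acetoxy group two bonds from C10, and it needs the exocyclic double bond to stay in place, secured by the hindered-base buffer, the sieves and the amine quench; the epoxy ketone, enone and acetate should be inert to the soft π-acid.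

**Compound list**

1 | methyl 3-methylbut-2-enoate | CC(C)=CC(=O)OC | starting material
2 | tert-butyl[(1-methoxy-3-methylbuta-1,3-dien-1-yl)oxy]dimethylsilane | C=C(C)C=C(OC)O[Si](C)(C)C(C)(C)C | intermediate
3 | (E)-but-2-enal | C/C=C/C=O | starting material
4 | ethynyltri(propan-2-yl)silane | C#C[Si](C(C)C)(C(C)C)C(C)C | starting material
5 | (3S)-3-methyl-5-[tri(propan-2-yl)silyl]pent-4-ynal | O=CC[C@H](C)C#C[Si](C(C)C)(C(C)C)C(C)C | intermediate
6 | methyl (2E,5R,7S)-5-hydroxy-3,7-dimethyl-9-[tri(propan-2-yl)silyl]non-2-en-8-ynoate | COC(=O)/C=C(\C)C[C@H](O)C[C@H](C)C#C[Si](C(C)C)(C(C)C)C(C)C | intermediate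
7 | methyl (2E,5R,7S)-5-hydroxy-3,7-dimethylnon-2-en-8-ynoate | COC(=O)/C=C(\C)C[C@H](O)C[C@H](C)C#C | intermediate
8 | methyl (2E,5R,7S)-3,7-dimethyl-5-[(triethylsilyl)oxy]non-2-en-8-ynoate | COC(=O)/C=C(\C)C[C@H](O[Si](CC)(CC)CC)C[C@H](C)C#C | intermediate
9 | (2E,5R,7S)-3,7-dimethyl-5-[(triethylsilyl)oxy]non-2-en-8-yn-1-ol | OC/C=C(\C)C[C@H](O[Si](CC)(CC)CC)C[C@H](C)C#C | intermediate
10 | (2E,5R,7S)-3,7-dimethyl-5-[(triethylsilyl)oxy]dec-2-en-8-yn-1-ol | OC/C=C(\C)C[C@H](O[Si](CC)(CC)CC)C[C@H](C)C#CC | intermediate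
11 | {(2S,3S)-3-methyl-3-[(2R,4S)-4-methyl-2-[(triethylsilyl)oxy]hept-5-yn-1-yl]oxiran-2-yl}methanol | OC[C@@H]1O[C@@]1(C)C[C@H](O[Si](CC)(CC)CC)C[C@H](C)C#CC | intermediate
12 | (2R,3S)-3-methyl-3-[(2R,4S)-4-methyl-2-[(triethylsilyl)oxy]hept-5-yn-1-yl]oxirane-2-carbaldehyde | O=C[C@@H]1O[C@@]1(C)C[C@H](O[Si](CC)(CC)CC)C[C@H](C)C#CC | intermediate
13 | 6-methylhept-5-en-2-one | CC(=O)CCC=C(C)C | starting material
14 | (2R)-2-methyl-2-(4-methylpent-3-en-1-yl)oxirane | CC(C)=CCC[C@]1(C)CO1 | intermediate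
15 | prop-1-yn-1-yllithium | [Li]C#CC | starting material
16 | (5R)-5,9-dimethyldec-8-en-2-yn-5-ol | CC#CC[C@](C)(O)CCC=C(C)C | intermediate
17 | (5R)-5,9-dimethyldec-8-en-2-yn-5-yl acetate | CC#CC[C@](C)(OC(C)=O)CCC=C(C)C | intermediate
18 | (5R,8E)-10-hydroxy-5,9-dimethyldec-8-en-2-yn-5-yl acetate | CC#CC[C@](C)(OC(C)=O)CC/C=C(\C)CO | intermediate
19 | (5R,8E)-10-bromo-5,9-dimethyldec-8-en-2-yn-5-yl acetate | CC#CC[C@](C)(OC(C)=O)CC/C=C(\C)CBr | intermediate
20 | (5R)-8-{hydroxy[(2S,3S)-3-methyl-3-{(2R,4S)-4-methyl-2-[(triethylsilyl)oxy]hept-5-yn-1-yl}oxiran-2-yl]methyl}-5,9-dimethyldec-9-en-2-yn-5-yl acetate (two centres unassigned) | CC#CC[C@](C)(OC(C)=O)CCC(C(C)=C)C(O)[C@@H]1O[C@@]1(C)C[C@H](O[Si](CC)(CC)CC)C[C@H](C)C#CC | intermediate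
21 | (5R)-5,9-dimethyl-8-{[(2R,3S)-3-methyl-3-{(2R,4S)-4-methyl-2-[(triethylsilyl)oxy]hept-5-yn-1-yl}oxiran-2-yl]carbonyl}dec-9-en-2-yn-5-yl acetate (C8 unassigned) | CC#CC[C@](C)(OC(C)=O)CCC(C(C)=C)C(=O)[C@@H]1O[C@@]1(C)C[C@H](O[Si](CC)(CC)CC)C[C@H](C)C#CC | intermediate
22 | (5R)-5,9-dimethyl-8-{[(2R,3S)-3-methyl-3-{(2R,4S)-4-methyl-2-[(triethylsilyl)oxy]hept-5-yn-1-yl}oxiran-2-yl]carbonyl}dec-8-en-2-yn-5-yl acetate | CC#CC[C@](C)(OC(C)=O)CCC(=C(C)C)C(=O)[C@@H]1O[C@@]1(C)C[C@H](O[Si](CC)(CC)CC)C[C@H](C)C#CC | intermediate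
23 | (3R,4S,6R,8S,12R)-12-acetoxy-3,4-epoxy-6-[(triethylsilyl)oxy]cembra-1(15)-en-9-yn-2-one | CC(=O)O[C@@]1(C)CC#C[C@@H](C)C[C@@H](O[Si](CC)(CC)CC)C[C@]2(C)O[C@H]2C(=O)C(=C(C)C)CC1 | intermediate
24 | (3R,4S,6R,8S,12R)-12-acetoxy-3,4-epoxy-6-hydroxycembra-1(15)-en-9-yn-2-one | CC(=O)O[C@@]1(C)CC#C[C@@H](C)C[C@@H](O)C[C@]2(C)O[C@H]2C(=O)C(=C(C)C)CC1 | intermediate
25 | (3R,4S,6R,8S,9Z,12R)-12-acetoxy-3,4:6,9-diepoxycembra-1(15),9-dien-2-one | CC(=O)O[C@@]1(C)C/C=C2\O[C@H](C[C@@H]2C)C[C@]2(C)O[C@H]2C(=O)C(=C(C)C)CC1 | target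

**Totals.** 19 steps in all. Longest linear sequence: 13 steps (steps 2–9, then 15–19).

**Steps most likely to fail**

Step 19. The hydroxyl may attack the distal alkyne carbon (6-endo closure), the exocyclic enol-ether double bond may migrate into the ring under adventitious acid, or the alkyne may be hydrated with help from the neighbouring acetate. The fallback sets out from 24 and comes back at 25, and replaces π-acid catalysis by a stoichiometric iodonium-triggered cyclisation followed by reductive removal of iodine. N-Iodosuccinimide with NaHCO3 in MeCN at −20 °C should give, by anti iodo-alkoxylation in the 5-exo mode under base buffer, (3R,4S,6R,8S,9E,12R)-12-acetoxy-3,4:6,9-diepoxy-10-iodocembra-1(15),9-dien-2-one F1. Palladium-catalysed formate reduction (Pd(OAc)2, PPh3, HCO2H, Et3N, DMF, rt) should then replace iodine by hydrogen with retention and give 25.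

Step 17. The alkylidyne may be deactivated by the epoxy ketone and enone oxygens, or acyclic diyne metathesis may outrun ring closure. The fallback sets out from 9 and 14 and comes back at 23; it installs the C9≡C10–C11 unit by acetylide opening of the epoxide and closes the ring at C1–C2 instead.
- 9 is protected (4-methoxybenzyl trichloroacetimidate, cat. La(OTf)3, toluene) as PMB ether 1-methoxy-4-({[(2E,5R,7S)-3,7-dimethyl-5-[(triethylsilyl)oxy]non-2-en-8-yn-1-yl]oxy}methyl)benzene F2.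
- Its lithium acetylide (n-BuLi; BF3·OEt2, THF, −78 °C) opens 14 to tertiary alcohol (2E,5R,7S,11R)-1-[(4-methoxybenzyl)oxy]-3,7,11,15-tetramethyl-5-[(triethylsilyl)oxy]hexadeca-2,14-dien-8-yn-11-ol F3.
- Ac2O/DMAP gives the 11-acetate of that alcohol F4.
- DDQ in buffered wet CH2Cl2 frees the allylic alcohol (2E,5R,7S,11R)-1-hydroxy-3,7,11,15-tetramethyl-5-[(triethylsilyl)oxy]hexadeca-2,14-dien-8-yn-11-yl acetate F5.
- Sharpless epoxidation with L-(+)-diethyl tartrate gives the (2S,3S)-2,3-epoxy alcohol F6.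
- SeO2/t-BuOOH oxidises the remaining prenyl terminus to the (14E)-1,16-diol F7.
- NBS/Me2S at −20 °C converts only the allylic hydroxyl into the 16-bromo epoxy alcohol F8.
- Dess–Martin oxidation gives the bromo epoxy aldehyde F9.
- CrCl2 in dilute THF closes the ring by intramolecular Nozaki–Hiyama allylation to the macrocyclic homoallylic alcohol (3S,4S,6R,8S,12R)-12-acetoxy-3,4-epoxy-2-hydroxy-6-[(triethylsilyl)oxy]cembra-15-en-9-yne F10 (C1 and C2 unassigned).
- Dess–Martin oxidation and DBU, as in step 16, then give 23.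

Step 16. Double-bond migration may stall because allylic strain in the tetrasubstituted enone leaves the deconjugated isopropenyl ketone competitive at equilibrium. The fallback sets out from 20 and comes back at 22, and forms the C1=C15 bond by elimination instead of equilibration. Mukaiyama hydration of the 1,1-disubstituted alkene (Mn(dpm)3 cat., PhSiH3, O2, iPrOH, 0 °C) should give the tertiary/secondary diol (5R)-8-{hydroxy[(2S,3S)-oxiranyl]methyl}-9-hydroxy-5,9-dimethyldec-2-yn-5-yl acetate F11. Dess–Martin oxidation of the secondary alcohol gives the β-hydroxy ketone F12. Dehydration with Martin sulfurane in CH2Cl2 at 0 °C, which removes the acidic C1–H, should give 22 under neutral conditions that do not re-equilibrate the enone.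

Further compounds
F1 | step 19 | (3R,4S,6R,8S,9E,12R)-12-acetoxy-3,4:6,9-diepoxy-10-iodocembra-1(15),9-dien-2-one | CC(=O)O[C@@]1(C)C/C(I)=C2\O[C@H](C[C@@H]2C)C[C@]2(C)O[C@H]2C(=O)C(=C(C)C)CC1
F2 | step 17 | 1-methoxy-4-({[(2E,5R,7S)-3,7-dimethyl-5-[(triethylsilyl)oxy]non-2-en-8-yn-1-yl]oxy}methyl)benzene | COc1ccc(COC/C=C(\C)C[C@H](O[Si](CC)(CC)CC)C[C@H](C)C#C)cc1
F3 | step 17 | (2E,5R,7S,11R)-1-[(4-methoxybenzyl)oxy]-3,7,11,15-tetramethyl-5-[(triethylsilyl)oxy]hexadeca-2,14-dien-8-yn-11-ol | COc1ccc(COC/C=C(\C)C[C@H](O[Si](CC)(CC)CC)C[C@H](C)C#CC[C@](C)(O)CCC=C(C)C)cc1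
F4 | step 17 | (2E,5R,7S,11R)-1-[(4-methoxybenzyl)oxy]-3,7,11,15-tetramethyl-5-[(triethylsilyl)oxy]hexadeca-2,14-dien-8-yn-11-yl acetate | COc1ccc(COC/C=C(\C)C[C@H](O[Si](CC)(CC)CC)C[C@H](C)C#CC[C@](C)(OC(C)=O)CCC=C(C)C)cc1
F5 | step 17 | (2E,5R,7S,11R)-1-hydroxy-3,7,11,15-tetramethyl-5-[(triethylsilyl)oxy]hexadeca-2,14-dien-8-yn-11-yl acetate | OC/C=C(\C)C[C@H](O[Si](CC)(CC)CC)C[C@H](C)C#CC[C@](C)(OC(C)=O)CCC=C(C)C
F6 | step 17 | (2S,3S)-2,3-epoxide of F5 (epoxy alcohol) | OC[C@@H]1O[C@@]1(C)C[C@H](O[Si](CC)(CC)CC)C[C@H](C)C#CC[C@](C)(OC(C)=O)CCC=C(C)C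
F7 | step 17 | (14E)-16-hydroxy derivative of F6 (1,16-diol) | OC[C@@H]1O[C@@]1(C)C[C@H](O[Si](CC)(CC)CC)C[C@H](C)C#CC[C@](C)(OC(C)=O)CC/C=C(\C)CO
F8 | step 17 | (14E)-16-bromo epoxy alcohol from F7 | OC[C@@H]1O[C@@]1(C)C[C@H](O[Si](CC)(CC)CC)C[C@H](C)C#CC[C@](C)(OC(C)=O)CC/C=C(\C)CBr
F9 | step 17 | (14E)-16-bromo epoxy aldehyde from F8 | O=C[C@@H]1O[C@@]1(C)C[C@H](O[Si](CC)(CC)CC)C[C@H](C)C#CC[C@](C)(OC(C)=O)CC/C=C(\C)CBr
F10 | step 17 | (3S,4S,6R,8S,12R)-12-acetoxy-3,4-epoxy-2-hydroxy-6-[(triethylsilyl)oxy]cembra-15-en-9-yne (C1, C2 unassigned) | CC(=O)O[C@@]1(C)CC#C[C@@H](C)C[C@@H](O[Si](CC)(CC)CC)C[C@]2(C)O[C@H]2C(O)C(C(C)=C)CC1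
F11 | step 16 | (5R)-9-hydroxy-8-{hydroxy[(2S,3S)-3-methyl-3-{(2R,4S)-4-methyl-2-[(triethylsilyl)oxy]hept-5-yn-1-yl}oxiran-2-yl]methyl}-5,9-dimethyldec-2-yn-5-yl acetate | CC#CC[C@](C)(OC(C)=O)CCC(C(C)(C)O)C(O)[C@@H]1O[C@@]1(C)C[C@H](O[Si](CC)(CC)CC)C[C@H](C)C#CC
F12 | step 16 | (5R)-9-hydroxy-5,9-dimethyl-8-{[(2R,3S)-3-methyl-3-{(2R,4S)-4-methyl-2-[(triethylsilyl)oxy]hept-5-yn-1-yl}oxiran-2-yl]carbonyl}dec-2-yn-5-yl acetate | CC#CC[C@](C)(OC(C)=O)CCC(C(C)(C)O)C(=O)[C@@H]1O[C@@]1(C)C[C@H](O[Si](CC)(CC)CC)C[C@H](C)C#CC
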